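The nine-membered ring (C1–C9) is not closed end to end but grown from a cyclopentane: C5, C4(Me), C8, C6 and C7 of the target form a 2-methylcyclopentane-1,3-dione skeleton, so breaking C4–C8 while making C1–C2 expands the five-membered ring by four atoms. An anionic oxy-Cope shift of a cis-1-cyclobutenyl-2-methyl-2-vinylcyclopentanol does this in one operation and delivers the cyclobutane-fused cyclononenone with C1 and C9 set. The precursor is assembled from two enantioenriched, stereochemically matched halves: a silyloxy vinyl ketone from the dione and a cyclobutenyl metal (C9–C11, C12 as dioxolane) from methacrolein and dichloroketene. The side chain is added last through a lactone that fixes the Z-alkene.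

Key step: step 11

Numbering: target numbering throughout (ring C1–C9 with C1/C9 at the fusion, cyclobutane C1/C9/C10/C11, side chain C12–C16).

Assumption: the C4 methyl group of the target lies on the outside of the nine-membered ring, so the (4S) ketone is taken to be the epimer favoured at equilibrium, and C4 is therefore set last by base equilibration.

Step 1
Reactants: 1 2-methylcyclopentane-1,3-dione
Product: 2 2-ethynyl-2-methylcyclopentane-1,3-dione
Conditions: TMS-EBX, TBAF, THF, −78 °C → rt
Reagents that add atoms: 1-[(trimethylsilyl)ethynyl]-1,2-benziodoxol-3(1H)-one (TMS-EBX) C[Si](C)(C)C#CI1OC(=O)c2ccccc21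
Why: Electrophilic α-alkynylation of a 2-substituted 1,3-dione enolate with an ethynylbenziodoxolone (fluoride unmasks the reagent, the acidic dione supplies the proton) is a known route to 2-ethynyl-1,3-dicarbonyls, and the rod-like ethynyl group is chosen over vinyl so that methyl is unambiguously the larger substituent in step 2.

Step 2
Reactants: 2 2-ethynyl-2-methylcyclopentane-1,3-dione
Product: 3 (2R,3S)-2-ethynyl-3-hydroxy-2-methylcyclopentan-1-one
Conditions: (R)-2-methyl-CBS-oxazaborolidine (cat.), catecholborane, toluene, −78 °C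
Reagents that add atoms: none
Why: Corey–Bakshi–Shibata desymmetrisation of a 2,2-disubstituted cyclopentane-1,3-dione, in which the catalyst fixes the (S) carbinol (quaternary carbon as the large group) and, of the two enantiotopic carbonyls, the one that can be reduced anti to methyl and syn to the slim ethynyl group reacts, so that OH ends cis to methyl (future C5 and C4).

Step 3
Reactants: 3 (2R,3S)-2-ethynyl-3-hydroxy-2-methylcyclopentan-1-one
Product: 4 (2R,3S)-3-(tert-butyldimethylsilyloxy)-2-ethynyl-2-methylcyclopentan-1-one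
Conditions: TBSOTf, 2,6-lutidine, CH2Cl2, −78 → 0 °C
Reagents that add atoms: tert-butyldimethylsilyl trifluoromethanesulfonate CC(C)(C)[Si](C)(C)OS(=O)(=O)C(F)(F)F
Why: Silylation of a hindered secondary alcohol with a silyl triflate and a hindered pyridine base is non-nucleophilic, so the β-hydroxy ketone cannot undergo retro-aldol cleavage.

Step 4
Reactants: 4 (2R,3S)-3-(tert-butyldimethylsilyloxy)-2-ethynyl-2-methylcyclopentan-1-one
Product: 5 (2R,3S)-3-(tert-butyldimethylsilyloxy)-2-methyl-2-vinylcyclopentan-1-one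
Conditions: H2 (1 atm), Lindlar catalyst (Pd/CaCO3 poisoned with Pb(OAc)2), quinoline, EtOAc, rt
Reagents that add atoms: none
Why: Lindlar semihydrogenation turns the terminal alkyne into the vinyl group and leaves ketone and silyl ether untouched.

Step 5
Reactants: 6 methacrolein
Product: 7 2-(prop-1-en-2-yl)-1,3-dioxolane
Conditions: TMSOCH2CH2OTMS, TMSOTf (cat.), CH2Cl2, −78 °C
Reagents that add atoms: 1,2-bis(trimethylsilyloxy)ethane C[Si](C)(C)OCCO[Si](C)(C)C
Why: Silyl-triflate-catalysed acetalisation with the bis-silyl ether of ethylene glycol (Noyori conditions) protects an enal at low temperature without conjugate addition or polymerisation.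

Step 6
Reactants: 7 2-(prop-1-en-2-yl)-1,3-dioxolane; 8 trichloroacetyl chloride
Product: 10 rac-2,2-dichloro-3-(1,3-dioxolan-2-yl)-3-methylcyclobutan-1-one, via dichloroketene 9 (not isolated)
Conditions: Zn–Cu couple, POCl3, Et2O, 35 °C
Reagents that add atoms: none
Why: Thermal [2+2] ketene–alkene cycloaddition of dichloroketene (from zinc dechlorination of the acid chloride) to a 1,1-disubstituted alkene joins the ketene carbonyl carbon to the CH2 terminus, so the quaternary carbon (future C11) becomes C3 of the cyclobutanone, while POCl3 ties up ZnCl2 and spares the acetal.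

Step 7
Reactants: 10 rac-2,2-dichloro-3-(1,3-dioxolan-2-yl)-3-methylcyclobutan-1-one
Product: 11 3-(1,3-dioxolan-2-yl)-3-methylcyclobutan-1-one
Conditions: Zn, NH4Cl, MeOH, rt
Reagents that add atoms: none
Why: Zinc reduction of an α,α-dichloroketone under buffered, non-acidic conditions keeps the dioxolane and gives an achiral ketone whose two α-CH2 groups are enantiotopic.

Step 8
Reactants: 11 3-(1,3-dioxolan-2-yl)-3-methylcyclobutan-1-one
Product: 13 (3S)-3-(1,3-dioxolan-2-yl)-3-methylcyclobut-1-en-1-yl trifluoromethanesulfonate, via lithium enolate 12 (not isolated)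
Conditions: (R,R)-bis(1-phenylethyl)amine, n-BuLi, LiCl, THF, −100 °C; then Comins' reagent, −100 → −78 °C
Reagents that add atoms: N-(5-chloropyridin-2-yl)bis(trifluoromethanesulfonyl)imide (Comins' reagent) O=S(=O)(N(c1ccc(Cl)cn1)S(=O)(=O)C(F)(F)F)C(F)(F)F
Why: Enantioselective deprotonation of a prochiral 3-substituted cyclobutanone by a chiral lithium amide followed by O-triflation of the enolate creates the C11 stereocentre by choosing one of the two enantiotopic CH2 groups (the (S,S)-amide would be used should the sense of induction prove opposite), and any (R) material is purged as a diastereomer after step 10.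

Step 9
Reactants: 13 (3S)-3-(1,3-dioxolan-2-yl)-3-methylcyclobut-1-en-1-yl trifluoromethanesulfonate
Product: 14 [(3S)-3-(1,3-dioxolan-2-yl)-3-methylcyclobut-1-en-1-yl]trimethylstannane
Conditions: (Me3Sn)2, Pd(PPh3)4 (cat.), LiCl, THF, 60 °C
Reagents that add atoms: hexamethylditin C[Sn](C)(C)[Sn](C)(C)C
Why: Palladium-catalysed stannylation of an enol triflate (Stille-type coupling with a distannane) keeps the position of the double bond and does not touch C11.

Step 10
Reactants: 14 [(3S)-3-(1,3-dioxolan-2-yl)-3-methylcyclobut-1-en-1-yl]trimethylstannane; 5 (2R,3S)-3-(tert-butyldimethylsilyloxy)-2-methyl-2-vinylcyclopentan-1-one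
Product: 17 (1S,2R,3S)-3-(tert-butyldimethylsilyloxy)-1-[(3S)-3-(1,3-dioxolan-2-yl)-3-methylcyclobut-1-en-1-yl]-2-methyl-2-vinylcyclopentan-1-ol, via cyclobutenyllithium 15 (not isolated), via cyclobutenylcerium dichloride 16 (not isolated)
Conditions: 14, MeLi, THF, −78 °C; CeCl3, −78 °C; then 5, −78 → 0 °C; aq. NH4Cl
Reagents that add atoms: none
Why: Tin–lithium exchange and transmetalation to a non-basic organocerium reagent allow 1,2-addition to the hindered, enolisable ketone on the face opposite the C4 methyl and the C5 silyloxy group, that is syn to the vinyl group, which sets C8 and gives the cis-dialkenyl carbinol (the diastereomer from residual (R)-14 is removed by chromatography).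

Step 11
Reactants: 17 (1S,2R,3S)-3-(tert-butyldimethylsilyloxy)-1-[(3S)-3-(1,3-dioxolan-2-yl)-3-methylcyclobut-1-en-1-yl]-2-methyl-2-vinylcyclopentan-1-ol
Product: 21 (1S,3Z,5S,9R,11S)-5-(tert-butyldimethylsilyloxy)-11-(1,3-dioxolan-2-yl)-4,11-dimethylbicyclo[7.2.0]undec-3-en-8-one, via potassium alkoxide 18 (not isolated), via potassium enolate 19 (not isolated), via cis-fused ketone 20 (not isolated)
Conditions: KH, 18-crown-6, THF, 0 °C → rt; then MeOH, 0 °C → rt; aq. NH4Cl
Reagents that add atoms: none
Why: Deprotonation gives a potassium alkoxide whose oxyanion weakens the C4–C8 bond and triggers a concerted [3,3] sigmatropic shift (anionic oxy-Cope rearrangement of a cis-1,2-dialkenylcycloalkanol, the known ring expansion of alkenyllithium adducts of 2-vinylcycloalkanones) that forms C1–C2 and breaks C4–C8. The nine-membered ring is not closed by cyclisation of a chain but arises by four-atom expansion of the cyclopentane through a six-membered boat transition state, the only one a cis arrangement on a five-membered ring allows, which leaves a (Z)-C3=C4 alkene and a C8=C9 enolate. C1 is set by this boat geometry: C2 can reach only the cyclobutene face that points towards C4, and in 17 this face carries the C11 methyl group because (S)-C11 is paired with the (1S,2R) carbinol, so C2 ends cis to methyl and anti to the dioxolane. C9 is set after the shift, by protonation of the enolate and methoxide equilibration α to the C8 ketone to the more stable trans ring fusion. The step therefore needs facial selectivity at the cyclobutene, which is secured by the matched configurations of the two halves and not by a free steric choice (the C11 epimer would be forced to bond syn to the dioxolane), and a concerted rather than fragmentative course, which the cis geometry and the strained cyclobutene favour.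

Step 12
Reactants: 21 (1S,3Z,5S,9R,11S)-5-(tert-butyldimethylsilyloxy)-11-(1,3-dioxolan-2-yl)-4,11-dimethylbicyclo[7.2.0]undec-3-en-8-one
Product: 22 (1S,4R,5S,9R,11S)-5-(tert-butyldimethylsilyloxy)-11-(1,3-dioxolan-2-yl)-4,11-dimethylbicyclo[7.2.0]undecan-8-one
Conditions: H2 (3 atm), Rh/Al2O3, EtOAc, rt
Reagents that add atoms: none
Why: Heterogeneous hydrogenation on Rh/Al2O3 saturates the trisubstituted ring alkene without reducing the ketone or cleaving the allylic silyl ether, and H2 should add to the exposed face turned away from C8/C9 to give mainly (4R), a configuration that is not relied on because C4 is reset in step 22.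

Step 13
Reactants: 22 (1S,4R,5S,9R,11S)-5-(tert-butyldimethylsilyloxy)-11-(1,3-dioxolan-2-yl)-4,11-dimethylbicyclo[7.2.0]undecan-8-one
Product: 23 2-[(1S,4R,5S,9R,11S)-5-(tert-butyldimethylsilyloxy)-4,11-dimethyl-8-methylidenebicyclo[7.2.0]undecan-11-yl]-1,3-dioxolane
Conditions: Ph3PCH3Br, KOtBu, toluene, 80 °C
Reagents that add atoms: methyltriphenylphosphonium bromide C[P+](c1ccccc1)(c1ccccc1)c1ccccc1.[Br-]
Why: Wittig methylenation with methylenetriphenylphosphorane at elevated temperature converts the hindered C8 ketone into the exocyclic alkene, and any C9 epimerisation by the basic ylide only returns the stable trans fusion.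

Step 14
Reactants: 23 2-[(1S,4R,5S,9R,11S)-5-(tert-butyldimethylsilyloxy)-4,11-dimethyl-8-methylidenebicyclo[7.2.0]undecan-11-yl]-1,3-dioxolane
Product: 24 (1S,4R,5S,9R,11S)-5-(tert-butyldimethylsilyloxy)-4,11-dimethyl-8-methylidenebicyclo[7.2.0]undecane-11-carbaldehyde
Conditions: PPTS, acetone/H2O, 55 °C
Reagents that add atoms: water O
Why: Mild acid hydrolysis of the dioxolane frees the C12 aldehyde, which cannot epimerise at quaternary C11, and pyridinium tosylate is too weak to shift the exocyclic alkene or cleave the secondary silyl ether.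

Step 15
Reactants: 24 (1S,4R,5S,9R,11S)-5-(tert-butyldimethylsilyloxy)-4,11-dimethyl-8-methylidenebicyclo[7.2.0]undecane-11-carbaldehyde
Product: 25 (1S)-1-[(1S,4R,5S,9R,11S)-5-(tert-butyldimethylsilyloxy)-4,11-dimethyl-8-methylidenebicyclo[7.2.0]undecan-11-yl]but-3-en-1-ol
Conditions: (−)-Ipc2BOMe, allylMgBr, Et2O, 0 °C → rt; then 24, −78 °C; NaOH, H2O2
Reagents that add atoms: allylmagnesium bromide C=CC[Mg]Br
Why: Brown asymmetric allylboration through a chair Zimmerman–Traxler transition state sets (S)-C12 under reagent control (same sense as with pivalaldehyde), which overrides the weak Felkin bias of a neopentyl aldehyde on a cyclobutane.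

Step 16
Reactants: 25 (1S)-1-[(1S,4R,5S,9R,11S)-5-(tert-butyldimethylsilyloxy)-4,11-dimethyl-8-methylidenebicyclo[7.2.0]undecan-11-yl]but-3-en-1-ol
Product: 26 (1S)-1-[(1S,4R,5S,9R,11S)-5-(tert-butyldimethylsilyloxy)-4,11-dimethyl-8-methylidenebicyclo[7.2.0]undecan-11-yl]but-3-en-1-yl 2-methylprop-2-enoate
Conditions: methacryloyl chloride, Et3N, DMAP (cat.), CH2Cl2, 0 °C → rt
Reagents that add atoms: methacryloyl chloride CC(=C)C(Cl)=O
Why: DMAP-catalysed acylation of the secondary alcohol with an acid chloride installs C15, its methyl group and C16 with retention at C12.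

Step 17
Reactants: 26 (1S)-1-[(1S,4R,5S,9R,11S)-5-(tert-butyldimethylsilyloxy)-4,11-dimethyl-8-methylidenebicyclo[7.2.0]undecan-11-yl]but-3-en-1-yl 2-methylprop-2-enoate
Product: 27 (6S)-6-[(1S,4R,5S,9R,11S)-5-(tert-butyldimethylsilyloxy)-4,11-dimethyl-8-methylidenebicyclo[7.2.0]undecan-11-yl]-3-methyl-5,6-dihydro-2H-pyran-2-one
Conditions: second-generation Grubbs catalyst RuCl2(=CHPh)(PCy3)(H2IMes) (cat.), CH2Cl2, 40 °C
Reagents that add atoms: none
Why: Ring-closing olefin metathesis of a methacrylate with a terminal alkene gives the α-methyl unsaturated δ-lactone, whose six-membered ring forces C13 and C16 cis on the new C14=C15 bond, while the hindered 1,1-disubstituted C8 methylene stays out of the catalytic cycle.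

Step 18
Reactants: 27 (6S)-6-[(1S,4R,5S,9R,11S)-5-(tert-butyldimethylsilyloxy)-4,11-dimethyl-8-methylidenebicyclo[7.2.0]undecan-11-yl]-3-methyl-5,6-dihydro-2H-pyran-2-one
Product: 28 (2Z,5S)-5-[(1S,4R,5S,9R,11S)-5-(tert-butyldimethylsilyloxy)-4,11-dimethyl-8-methylidenebicyclo[7.2.0]undecan-11-yl]-2-methylpent-2-ene-1,5-diol
Conditions: DIBAL-H (i-Bu2AlH), CH2Cl2, −78 → 0 °C; aq. potassium sodium tartrate (KNaC4H4O6)
Reagents that add atoms: none
Why: Exhaustive 1,2-reduction of the unsaturated lactone with an aluminium hydride opens the ring to the allylic diol with the Z geometry of the ring alkene retained.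

Step 19
Reactants: 28 (2Z,5S)-5-[(1S,4R,5S,9R,11S)-5-(tert-butyldimethylsilyloxy)-4,11-dimethyl-8-methylidenebicyclo[7.2.0]undecan-11-yl]-2-methylpent-2-ene-1,5-diol
Product: 29 (2Z,5S)-5-[(1S,4R,5S,9R,11S)-5-(tert-butyldimethylsilyloxy)-4,11-dimethyl-8-methylidenebicyclo[7.2.0]undecan-11-yl]-2-methylpent-2-ene-1,5-diyl diacetate
Conditions: Ac2O, pyridine, DMAP (cat.), CH2Cl2, rt
Reagents that add atoms: acetic anhydride CC(=O)OC(C)=O
Why: Nucleophile-catalysed acetylation esterifies both the primary allylic and the hindered secondary hydroxyl group while C5 is still masked as its silyl ether.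

Step 20
Reactants: 29 (2Z,5S)-5-[(1S,4R,5S,9R,11S)-5-(tert-butyldimethylsilyloxy)-4,11-dimethyl-8-methylidenebicyclo[7.2.0]undecan-11-yl]-2-methylpent-2-ene-1,5-diyl diacetate
Product: 30 (2Z,5S)-5-[(1S,4R,5S,9R,11S)-5-hydroxy-4,11-dimethyl-8-methylidenebicyclo[7.2.0]undecan-11-yl]-2-methylpent-2-ene-1,5-diyl diacetate
Conditions: HF·pyridine, pyridine, THF, 0 °C → rt
Reagents that add atoms: none
Why: Fluoride cleavage of the secondary silyl ether with buffered HF·pyridine leaves acetates and both alkenes intact.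

Step 21
Reactants: 30 (2Z,5S)-5-[(1S,4R,5S,9R,11S)-5-hydroxy-4,11-dimethyl-8-methylidenebicyclo[7.2.0]undecan-11-yl]-2-methylpent-2-ene-1,5-diyl diacetate
Product: 31 (2Z,5S)-5-[(1S,4R,9R,11S)-4,11-dimethyl-8-methylidene-5-oxobicyclo[7.2.0]undecan-11-yl]-2-methylpent-2-ene-1,5-diyl diacetate
Conditions: Dess–Martin periodinane, NaHCO3, CH2Cl2, 0 °C → rt
Reagents that add atoms: none
Why: Dess–Martin oxidation converts the secondary alcohol into the C5 ketone under buffered conditions that touch neither the alkenes nor the acetates.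

Step 22
Reactants: 31 (2Z,5S)-5-[(1S,4R,9R,11S)-4,11-dimethyl-8-methylidene-5-oxobicyclo[7.2.0]undecan-11-yl]-2-methylpent-2-ene-1,5-diyl diacetate
Product: 32 (2Z,5S)-5-[(1S,4S,9R,11S)-4,11-dimethyl-8-methylidene-5-oxobicyclo[7.2.0]undecan-11-yl]-2-methylpent-2-ene-1,5-diyl diacetate (CNP0244219.2)
Conditions: DBU, toluene, rt
Reagents that add atoms: none
Why: Base-mediated epimerisation α to the C5 ketone (thermodynamic control through the enolate) should move the C4 methyl group to the outside of the nine-membered ring to give (4S), while DBU in an aprotic solvent spares the acetates and C1, C9, C11 and C12 are not enolisable.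

Compound list
1 | 2-methylcyclopentane-1,3-dione | CC1C(=O)CCC1=O | starting material
2 | 2-ethynyl-2-methylcyclopentane-1,3-dione | C#CC1(C)C(=O)CCC1=O | intermediate
3 | (2R,3S)-2-ethynyl-3-hydroxy-2-methylcyclopentan-1-one (OH cis to methyl) | C#C[C@]1(C)[C@@H](O)CCC1=O | intermediate
4 | (2R,3S)-3-(tert-butyldimethylsilyloxy)-2-ethynyl-2-methylcyclopentan-1-one | C#C[C@]1(C)[C@@H](O[Si](C)(C)C(C)(C)C)CCC1=O | intermediate
5 | (2R,3S)-3-(tert-butyldimethylsilyloxy)-2-methyl-2-vinylcyclopentan-1-one (OTBS cis to methyl) | C=C[C@]1(C)[C@@H](O[Si](C)(C)C(C)(C)C)CCC1=O | intermediate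
6 | methacrolein | CC(=C)C=O | starting material
7 | 2-(prop-1-en-2-yl)-1,3-dioxolane | CC(=C)C1OCCO1 | intermediate
8 | trichloroacetyl chloride | ClC(=O)C(Cl)(Cl)Cl | starting material
9 | dichloroketene (not isolated) | ClC(Cl)=C=O | intermediate
10 | rac-2,2-dichloro-3-(1,3-dioxolan-2-yl)-3-methylcyclobutan-1-one | O=C1CC(C)(C2OCCO2)C1(Cl)Cl | intermediate
11 | 3-(1,3-dioxolan-2-yl)-3-methylcyclobutan-1-one (achiral) | O=C1CC(C)(C2OCCO2)C1 | intermediate
12 | lithium (3S)-3-(1,3-dioxolan-2-yl)-3-methylcyclobut-1-en-1-olate (not isolated) | [Li]OC1=C[C@@](C)(C2OCCO2)C1 | intermediate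
13 | (3S)-3-(1,3-dioxolan-2-yl)-3-methylcyclobut-1-en-1-yl trifluoromethanesulfonate | O=S(=O)(OC1=C[C@@](C)(C2OCCO2)C1)C(F)(F)F | intermediate
14 | [(3S)-3-(1,3-dioxolan-2-yl)-3-methylcyclobut-1-en-1-yl]trimethylstannane | C[Sn](C)(C)C1=C[C@@](C)(C2OCCO2)C1 | intermediate
15 | [(3S)-3-(1,3-dioxolan-2-yl)-3-methylcyclobut-1-en-1-yl]lithium (not isolated) | [Li]C1=C[C@@](C)(C2OCCO2)C1 | intermediate
16 | dichloro[(3S)-3-(1,3-dioxolan-2-yl)-3-methylcyclobut-1-en-1-yl]cerium (not isolated) | Cl[Ce](Cl)C1=C[C@@](C)(C2OCCO2)C1 | intermediate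
17 | (1S,2R,3S)-3-(tert-butyldimethylsilyloxy)-1-[(3S)-3-(1,3-dioxolan-2-yl)-3-methylcyclobut-1-en-1-yl]-2-methyl-2-vinylcyclopentan-1-ol (cyclobutenyl cis to vinyl; OH, methyl and OTBS on the other face) | C=C[C@]1(C)[C@@H](O[Si](C)(C)C(C)(C)C)CC[C@]1(O)C2=C[C@@](C)(C3OCCO3)C2 | intermediate
18 | potassium alkoxide of 17 (not isolated) | C=C[C@]1(C)[C@@H](O[Si](C)(C)C(C)(C)C)CC[C@]1(O[K])C2=C[C@@](C)(C3OCCO3)C2 | intermediate
19 | potassium C8=C9 enolate of the ring-expanded ketone, (Z)-C3=C4 (not isolated) | [K]O/C1=C2\C[C@](C)(C3OCCO3)[C@H]2C/C=C(C)\[C@@H](O[Si](C)(C)C(C)(C)C)CC1 | intermediate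
20 | cis-fused C9 epimer of 21 (not isolated) | O=C1CC[C@H](O[Si](C)(C)C(C)(C)C)/C(C)=C\C[C@H]2[C@@H]1C[C@]2(C)C3OCCO3 | intermediate
21 | (1S,3Z,5S,9R,11S)-5-(tert-butyldimethylsilyloxy)-11-(1,3-dioxolan-2-yl)-4,11-dimethylbicyclo[7.2.0]undec-3-en-8-one (trans fusion; C2 cis to the C11 methyl) | O=C1CC[C@H](O[Si](C)(C)C(C)(C)C)/C(C)=C\C[C@H]2[C@H]1C[C@]2(C)C3OCCO3 | intermediate
22 | (1S,4R,5S,9R,11S)-5-(tert-butyldimethylsilyloxy)-11-(1,3-dioxolan-2-yl)-4,11-dimethylbicyclo[7.2.0]undecan-8-one (4R expected; C4 reset in step 22) | O=C1CC[C@H](O[Si](C)(C)C(C)(C)C)[C@H](C)CC[C@H]2[C@H]1C[C@]2(C)C3OCCO3 | intermediate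
23 | 2-[(1S,4R,5S,9R,11S)-5-(tert-butyldimethylsilyloxy)-4,11-dimethyl-8-methylidenebicyclo[7.2.0]undecan-11-yl]-1,3-dioxolane | C=C1CC[C@H](O[Si](C)(C)C(C)(C)C)[C@H](C)CC[C@H]2[C@H]1C[C@]2(C)C3OCCO3 | intermediate
24 | (1S,4R,5S,9R,11S)-5-(tert-butyldimethylsilyloxy)-4,11-dimethyl-8-methylidenebicyclo[7.2.0]undecane-11-carbaldehyde | C=C1CC[C@H](O[Si](C)(C)C(C)(C)C)[C@H](C)CC[C@H]2[C@H]1C[C@]2(C)C=O | intermediate
25 | (1S)-1-[(1S,4R,5S,9R,11S)-5-(tert-butyldimethylsilyloxy)-4,11-dimethyl-8-methylidenebicyclo[7.2.0]undecan-11-yl]but-3-en-1-ol | C=C1CC[C@H](O[Si](C)(C)C(C)(C)C)[C@H](C)CC[C@H]2[C@H]1C[C@]2(C)[C@H](CC=C)O | intermediate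
26 | methacrylate ester of 25 | C=C1CC[C@H](O[Si](C)(C)C(C)(C)C)[C@H](C)CC[C@H]2[C@H]1C[C@]2(C)[C@H](CC=C)OC(=O)C(C)=C | intermediate
27 | (6S)-6-[(1S,4R,5S,9R,11S)-5-(tert-butyldimethylsilyloxy)-4,11-dimethyl-8-methylidenebicyclo[7.2.0]undecan-11-yl]-3-methyl-5,6-dihydro-2H-pyran-2-one | C=C1CC[C@H](O[Si](C)(C)C(C)(C)C)[C@H](C)CC[C@H]2[C@H]1C[C@]2(C)[C@@H]3CC=C(C)C(=O)O3 | intermediate
28 | (2Z,5S)-5-[(1S,4R,5S,9R,11S)-5-(tert-butyldimethylsilyloxy)-4,11-dimethyl-8-methylidenebicyclo[7.2.0]undecan-11-yl]-2-methylpent-2-ene-1,5-diol | C=C1CC[C@H](O[Si](C)(C)C(C)(C)C)[C@H](C)CC[C@H]2[C@H]1C[C@]2(C)[C@H](C/C=C(/C)CO)O | intermediate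
29 | diacetate of 28 | C=C1CC[C@H](O[Si](C)(C)C(C)(C)C)[C@H](C)CC[C@H]2[C@H]1C[C@]2(C)[C@H](C/C=C(/C)COC(C)=O)OC(C)=O | intermediate
30 | C5 alcohol: (2Z,5S)-5-[(1S,4R,5S,9R,11S)-5-hydroxy-4,11-dimethyl-8-methylidenebicyclo[7.2.0]undecan-11-yl]-2-methylpent-2-ene-1,5-diyl diacetate | C=C1CC[C@H](O)[C@H](C)CC[C@H]2[C@H]1C[C@]2(C)[C@H](C/C=C(/C)COC(C)=O)OC(C)=O | intermediate
31 | (4R) ketone, C4 epimer of the target | C=C1CCC(=O)[C@H](C)CC[C@H]2[C@H]1C[C@]2(C)[C@H](C/C=C(/C)COC(C)=O)OC(C)=O | intermediate
32 | CNP0244219.2: (2Z,5S)-5-[(1S,4S,9R,11S)-4,11-dimethyl-8-methylidene-5-oxobicyclo[7.2.0]undecan-11-yl]-2-methylpent-2-ene-1,5-diyl diacetate | C=C1CCC(=O)[C@@H](C)CC[C@H]2[C@H]1C[C@]2(C)[C@H](C/C=C(/C)COC(C)=O)OC(C)=O | target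

Total step count: 22. Longest linear sequence: 18 steps (steps 5–22, from methacrolein); the ketone branch (steps 1–4) joins at step 10.

Steps most likely to fail

Step 11. The alkoxide may cleave C4–C8 heterolytically (a tethered allyl anion that then loses silanolate) faster than it rearranges, or the boat may be too crowded by the C4 methyl and the substituted cyclobutene. The fallback replaces the vinyl terminus by an alkyne, whose linear carbon needs no boat. It sets out from ketone 4 (before the Lindlar step) and the cerium reagent 16 made from 14: their 1,2-addition, syn to the slim ethynyl group, should give the ethynyl carbinol F1. KH/18-crown-6 should then induce an acetylenic anionic oxy-Cope shift (C2 to C1, C4–C8 cleaved) to the nine-membered cyclic allenyl ketone F2, trans-fused after the same methoxide equilibration. Hydrogenation over Rh/Al2O3 saturates the C2=C3=C4 allene, and the fallback comes back to the route at 22 (either C4 epimer converges in step 22).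

Step 8. The chiral amide may discriminate poorly between the two enantiotopic CH2 groups, because methyl and dioxolanyl differ little in size, leaving low enantiomeric purity at C11. The fallback gives up asymmetric induction in favour of resolution through the enantiopure partner. It sets out from 11: LDA and Comins' reagent give the racemic enol triflate F3, and stannylation as in step 9 gives the racemic stannane F4. Its cerium reagent (in excess) adds to enantiopure 5 to give 17 together with its C11 epimer F5; the two diastereomers are separated by chromatography (F5 could also be left behind in step 11, where it would have to bond syn to the dioxolane). The fallback comes back at 17.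

Step 22. The equilibrium at C4 may lie on the side of the (4R) ketone or be poorly biased, contrary to the assumption above. The fallback switches from thermodynamic to kinetic control. It sets out from 31: TMSOTf/Et3N gives the more substituted C4=C5 trimethylsilyl enol ether F6, and fluoride-triggered protonation at −78 °C (TBAF buffered with AcOH) protonates C4 from the open face, which should give the contra-thermodynamic epimer. The fallback comes back at 32.

Further compounds
F1 | step 11 | (1S,2R,3S)-3-(tert-butyldimethylsilyloxy)-1-[(3S)-3-(1,3-dioxolan-2-yl)-3-methylcyclobut-1-en-1-yl]-2-ethynyl-2-methylcyclopentan-1-ol | C#C[C@]1(C)[C@@H](O[Si](C)(C)C(C)(C)C)CC[C@]1(O)C2=C[C@@](C)(C3OCCO3)C2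
F2 | step 11 | (1S,5S,9R,11S)-5-(tert-butyldimethylsilyloxy)-11-(1,3-dioxolan-2-yl)-4,11-dimethylbicyclo[7.2.0]undeca-2,3-dien-8-one (axial configuration of the allene immaterial) | O=C1CC[C@H](O[Si](C)(C)C(C)(C)C)C(C)=C=C[C@H]2[C@H]1C[C@]2(C)C3OCCO3
F3 | step 8 | rac-3-(1,3-dioxolan-2-yl)-3-methylcyclobut-1-en-1-yl trifluoromethanesulfonate | O=S(=O)(OC1=CC(C)(C2OCCO2)C1)C(F)(F)F
F4 | step 8 | rac-[3-(1,3-dioxolan-2-yl)-3-methylcyclobut-1-en-1-yl]trimethylstannane | C[Sn](C)(C)C1=CC(C)(C2OCCO2)C1
F5 | step 8 | C11 epimer of 17: (1S,2R,3S)-3-(tert-butyldimethylsilyloxy)-1-[(3R)-3-(1,3-dioxolan-2-yl)-3-methylcyclobut-1-en-1-yl]-2-methyl-2-vinylcyclopentan-1-ol | C=C[C@]1(C)[C@@H](O[Si](C)(C)C(C)(C)C)CC[C@]1(O)C2=C[C@](C)(C3OCCO3)C2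
F6 | step 22 | C4=C5 trimethylsilyl enol ether of 31 (ring carbons C3 and C6 cis) | C=C1CC/C(O[Si](C)(C)C)=C(C)\CC[C@H]2[C@H]1C[C@]2(C)[C@H](C/C=C(/C)COC(C)=O)OC(C)=O
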